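**Retrosynthetic overview**
1. Target 35 ⇒ macrocyclic epoxy alcohol 33 + 4-methoxybenzoyl chloride (acylation last).
2. The 11-membered carbocycle ⇒ open-chain epoxy aldehyde / tetrazolyl sulfone 29, closed at C8=C9 by intramolecular Julia–Kocienski olefination, then diimide saturation.
3. Key C1–C11 bond ⇒ enal 10 + prenylborane 15: intermolecular asymmetric carbonyl allylation (reverse prenylation) sets C1 and the gem-dimethyl carbon; its vinyl group becomes C9/C10.
4. Enal 10 ⇒ geraniol: SeO2 oxidation at C8, then Sharpless epoxidation sets C6 and C7.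
5. Ring order: oxirane first (step 3), 11-membered ring last (step 15).

Assumption: ring positions are labelled C1–C11 as in the final ring (C1 acyloxy carbon, C2=C3 alkene, C6/C7 oxirane carbons, C11 gem-dimethyl carbon), the labels are kept for open-chain precursors, and reagents named only in Conditions lines are bought.

**Step 1**
Reactants: 1 geraniol; 2 tert-butyl(chloro)diphenylsilane
Product: 3 tert-butyl{[(2E)-3,7-dimethylocta-2,6-dien-1-yl]oxy}diphenylsilane
Conditions: imidazole, DMF, 0 °C → rt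
Reagents that add atoms: tert-butyl(chloro)diphenylsilane, CC(C)(C)[Si](Cl)(c1ccccc1)c1ccccc1
Why: Silyl ether protection of the primary allylic alcohol gives a robust ether that also deactivates the 2,3-alkene towards the next oxidations; no stereocentre is formed.

**Step 2**
Reactants: 3 geranyl silyl ether; 4 tert-butyl hydroperoxide
Product: 5 (2E,6E)-8-{[tert-butyl(diphenyl)silyl]oxy}-2,6-dimethylocta-2,6-dien-1-ol
Conditions: SeO2 (cat.), t-BuOOH, salicylic acid (cat.), CH2Cl2, 0 °C → rt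
Reagents that add atoms: tert-butyl hydroperoxide, CC(C)(C)OO
Why: SeO2 allylic oxidation (ene reaction then [2,3]-sigmatropic shift) hydroxylates the E-methyl group of the more electron-rich distal alkene, so C8 ends up trans to C5 and no stereocentre is formed.

**Step 3**
Reactants: 5 allylic alcohol; 4 tert-butyl hydroperoxide
Product: 6 {(2R,3R)-3-[(3E)-5-{[tert-butyl(diphenyl)silyl]oxy}-3-methylpent-3-en-1-yl]-2-methyloxiran-2-yl}methanol
Conditions: Ti(OiPr)4 (10 mol %), D-(−)-diethyl tartrate (12 mol %), t-BuOOH, 4 Å MS, CH2Cl2, −20 °C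
Reagents that add atoms: tert-butyl hydroperoxide, CC(C)(C)OO
Why: Katsuki–Sharpless asymmetric epoxidation touches only the alkene with the free allylic OH, and with D-(−)-tartrate an E-2-methylallylic alcohol gives the (2R,3R)-epoxy alcohol (mirror image of the 2S,3S series from L-(+)-tartrate), which fixes C6 as R and C7 as R.

**Step 4**
Reactants: 6 epoxy alcohol; 7 1-(chloromethyl)-4-methoxybenzene
Product: 8 tert-butyl{[(2E)-5-[(2R,3R)-3-{[(4-methoxyphenyl)methoxy]methyl}-3-methyloxiran-2-yl]-3-methylpent-2-en-1-yl]oxy}diphenylsilane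
Conditions: NaH, n-Bu4NI (cat.), THF/DMF, 0 °C → rt
Reagents that add atoms: 1-(chloromethyl)-4-methoxybenzene, COc1ccc(CCl)cc1
Why: Williamson etherification of the primary alkoxide in aprotic medium outruns Payne rearrangement, so C6 and C7 are untouched.

**Step 5**
Reactants: 8 bis-ether
Product: 9 (2E)-5-[(2R,3R)-3-{[(4-methoxyphenyl)methoxy]methyl}-3-methyloxiran-2-yl]-3-methylpent-2-en-1-ol
Conditions: n-Bu4NF, THF, 0 °C → rt
Reagents that add atoms: none
Why: Fluoride-induced desilylation frees the allylic alcohol while the benzyl-type ether and the epoxide are inert.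

**Step 6**
Reactants: 9 allylic alcohol
Product: 10 (2E)-5-[(2R,3R)-3-{[(4-methoxyphenyl)methoxy]methyl}-3-methyloxiran-2-yl]-3-methylpent-2-enal
Conditions: MnO2, CH2Cl2, rt
Reagents that add atoms: none
Why: MnO2 oxidation is selective for the allylic alcohol and gives the E-enal without double-bond isomerisation or epoxide opening.

**Step 7**
Reactants: 11 (−)-α-pinene; 12 borane–dimethyl sulfide
Product: 13 (+)-diisopinocampheylborane
Conditions: THF, 0 °C, 3 d (excess 11), crystalline solid collected under N2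
Reagents that add atoms: borane–dimethyl sulfide, C[S+](C)[BH3-]
Why: Brown hydroboration adds B–H to the alkene face anti to the gem-dimethyl bridge, and crystallisation of the dialkylborane in the presence of excess pinene upgrades its enantiomeric purity.

**Step 8 (key step)**
Reactants: 10 enal; 13 (+)-diisopinocampheylborane; 14 3-methylbuta-1,2-diene
Product: 17 (4S,5E)-8-[(2R,3R)-3-{[(4-methoxyphenyl)methoxy]methyl}-3-methyloxiran-2-yl]-3,3,6-trimethylocta-1,5-dien-4-ol, via B-prenyldiisopinocampheylborane 15 (not isolated), via borinate ester 16 (not isolated)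
Conditions: 13 + 14, THF, −25 °C; then 10, −78 °C; then NaBO3·4H2O, THF/H2O, rt
Reagents that add atoms: 3-methylbuta-1,2-diene, CC(C)=C=C
Why: Brown asymmetric carbonyl allylation (reverse prenylation): the allylborane delivers its γ-carbon through a chair Zimmerman–Traxler transition state, and the isopinocampheyl groups from (−)-α-pinene direct attack to the Re face of the enal, which sets C1 as S and forms the C1–C11 bond with the gem-dimethyl quaternary carbon.

**Step 9**
Reactants: 17 homoallylic alcohol; 18 chlorotriethylsilane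
Product: 19 triethyl{[(4S,5E)-8-[(2R,3R)-3-{[(4-methoxyphenyl)methoxy]methyl}-3-methyloxiran-2-yl]-3,3,6-trimethylocta-1,5-dien-4-yl]oxy}silane
Conditions: imidazole, DMAP (cat.), DMF, rt
Reagents that add atoms: chlorotriethylsilane, CC[Si](Cl)(CC)CC
Why: Silyl ether protection under neutral conditions masks the hindered C1 hydroxyl for the borane, oxidant and carbanion steps without risk to the epoxide; C1 is not touched.

**Step 10**
Reactants: 19 silyl ether; 20 9-borabicyclo[3.3.1]nonane; 21 hydrogen peroxide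
Product: 23 (4S,5E)-8-[(2R,3R)-3-{[(4-methoxyphenyl)methoxy]methyl}-3-methyloxiran-2-yl]-3,3,6-trimethyl-4-[(triethylsilyl)oxy]oct-5-en-1-ol, via B-alkyl-9-BBN adduct 22 (not isolated)
Conditions: 9-BBN, THF, 0 °C → rt; then NaOH, 30% H2O2, 0 °C
Reagents that add atoms: hydrogen peroxide, OO
Why: Anti-Markovnikov hydroboration–oxidation with the bulky 9-BBN takes only the monosubstituted vinyl group (the trisubstituted alkene and the epoxide do not react) and gives the C9 primary alcohol.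

**Step 11**
Reactants: 23 primary alcohol; 24 1-phenyl-1H-tetrazole-5-thiol
Product: 25 5-{[(4S,5E)-8-[(2R,3R)-3-{[(4-methoxyphenyl)methoxy]methyl}-3-methyloxiran-2-yl]-3,3,6-trimethyl-4-[(triethylsilyl)oxy]oct-5-en-1-yl]sulfanyl}-1-phenyl-1H-tetrazole
Conditions: PPh3, DIAD, THF, 0 °C → rt
Reagents that add atoms: 1-phenyl-1H-tetrazole-5-thiol, SC1=NN=NN1c1ccccc1
Why: Mitsunobu thioetherification displaces the activated primary alcohol by the acidic thiol in an SN2 process under neutral conditions that spare the epoxide.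

**Step 12**
Reactants: 25 sulfide; 21 hydrogen peroxide
Product: 27 5-{[(4S,5E)-8-[(2R,3R)-3-{[(4-methoxyphenyl)methoxy]methyl}-3-methyloxiran-2-yl]-3,3,6-trimethyl-4-[(triethylsilyl)oxy]oct-5-en-1-yl]sulfonyl}-1-phenyl-1H-tetrazole, via sulfoxide 26 (not isolated)
Conditions: (NH4)6Mo7O24·4H2O (cat.), 30% H2O2, EtOH, 0 °C → rt
Reagents that add atoms: hydrogen peroxide, OO
Why: Molybdate-catalysed sulfide oxidation is chemoselective for sulfur and leaves the unfunctionalised trisubstituted alkene and the epoxide alone.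

**Step 13**
Reactants: 27 sulfone
Product: 28 {(2R,3R)-2-methyl-3-[(3E,5S)-3,6,6-trimethyl-8-[(1-phenyl-1H-tetrazol-5-yl)sulfonyl]-5-[(triethylsilyl)oxy]oct-3-en-1-yl]oxiran-2-yl}methanol
Conditions: DDQ, CH2Cl2/pH 7 buffer (10:1), 0 °C → rt
Reagents that add atoms: none
Why: Oxidative cleavage of the 4-methoxybenzyl ether by DDQ (hydride abstraction, then hydrolysis of the oxocarbenium ion) is neutral and orthogonal to the silyl ether, the sulfone and the epoxide.

**Step 14**
Reactants: 28 epoxy alcohol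
Product: 29 (2S,3R)-2-methyl-3-[(3E,5S)-3,6,6-trimethyl-8-[(1-phenyl-1H-tetrazol-5-yl)sulfonyl]-5-[(triethylsilyl)oxy]oct-3-en-1-yl]oxirane-2-carbaldehyde
Conditions: Dess–Martin periodinane, pyridine, CH2Cl2, 0 °C → rt
Reagents that add atoms: none
Why: Buffered Dess–Martin oxidation gives the epoxy aldehyde, which cannot epimerise because C7 is quaternary (the descriptor at C7 changes to S only through the priority rules).

**Step 15**
Reactants: 29 epoxy aldehyde sulfone
Product: 31 triethyl{[(1R,6S,7E,11R)-1,5,5,8-tetramethyl-12-oxabicyclo[9.1.0]dodeca-2,7-dien-6-yl]oxy}silane, via macrocyclic β-alkoxy sulfone potassium salt 30 (not isolated)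
Conditions: KN(SiMe3)2 (slow addition), THF, −78 °C → rt, 1 mM
Reagents that add atoms: none
Why: Intramolecular Julia–Kocienski olefination: the sulfonyl carbanion at C9 adds to the non-enolisable epoxy aldehyde, and Smiles rearrangement with loss of SO2 and tetrazolate closes the 11-membered ring as the C8=C9 alkene, whose geometry does not matter because it is removed in step 16.

**Step 16**
Reactants: 31 macrocyclic diene
Product: 32 triethyl{[(1R,4E,6S,11R)-4,7,7,11-tetramethyl-12-oxabicyclo[9.1.0]dodec-4-en-6-yl]oxy}silane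
Conditions: 2-nitrobenzenesulfonyl hydrazide, Et3N, CH2Cl2, rt
Reagents that add atoms: none
Why: Diimide reduction transfers H2 in a concerted, metal-free way to the 1,2-disubstituted C8=C9 alkene far faster than to the trisubstituted C2=C3 alkene and cannot hydrogenolyse the vinyl epoxide or the allylic C–O bond.

**Step 17**
Reactants: 32 silyl ether
Product: 33 (1R,4E,6S,11R)-4,7,7,11-tetramethyl-12-oxabicyclo[9.1.0]dodec-4-en-6-ol
Conditions: n-Bu4NF, THF, rt
Reagents that add atoms: none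
Why: Fluoride-induced desilylation frees the C1 alcohol with retention, since only the Si–O bond is broken.

**Step 18**
Reactants: 33 macrocyclic alcohol; 34 4-methoxybenzoyl chloride
Product: 35 (1R,4E,6S,11R)-4,7,7,11-tetramethyl-12-oxabicyclo[9.1.0]dodec-4-en-6-yl 4-methoxybenzoate (target)
Conditions: Et3N, DMAP, CH2Cl2, 0 → 40 °C
Reagents that add atoms: 4-methoxybenzoyl chloride, COc1ccc(C(Cl)=O)cc1
Why: DMAP-catalysed acylation (nucleophilic catalysis through the acylpyridinium ion) esterifies the hindered alcohol at oxygen, so C1 keeps its S configuration and the epoxide survives the basic medium.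

**Compound list**
1 | geraniol; (2E)-3,7-dimethylocta-2,6-dien-1-ol | CC(C)=CCC/C(C)=C/CO | starting material
2 | tert-butyl(chloro)diphenylsilane | CC(C)(C)[Si](Cl)(c1ccccc1)c1ccccc1 | starting material
3 | tert-butyl{[(2E)-3,7-dimethylocta-2,6-dien-1-yl]oxy}diphenylsilane | CC(C)=CCC/C(C)=C/CO[Si](c1ccccc1)(c1ccccc1)C(C)(C)C | intermediate
4 | tert-butyl hydroperoxide | CC(C)(C)OO | starting material
5 | (2E,6E)-8-{[tert-butyl(diphenyl)silyl]oxy}-2,6-dimethylocta-2,6-dien-1-ol | OC/C(C)=C/CC/C(C)=C/CO[Si](c1ccccc1)(c1ccccc1)C(C)(C)C | intermediate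
6 | {(2R,3R)-3-[(3E)-5-{[tert-butyl(diphenyl)silyl]oxy}-3-methylpent-3-en-1-yl]-2-methyloxiran-2-yl}methanol | CC(C)(C)[Si](c1ccccc1)(c1ccccc1)OC/C=C(\C)CC[C@H]1O[C@]1(C)CO | intermediate
7 | 1-(chloromethyl)-4-methoxybenzene | COc1ccc(CCl)cc1 | starting material
8 | tert-butyl{[(2E)-5-[(2R,3R)-3-{[(4-methoxyphenyl)methoxy]methyl}-3-methyloxiran-2-yl]-3-methylpent-2-en-1-yl]oxy}diphenylsilane | CC(C)(C)[Si](c1ccccc1)(c1ccccc1)OC/C=C(\C)CC[C@H]1O[C@]1(C)COCc1ccc(OC)cc1 | intermediate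
9 | (2E)-5-[(2R,3R)-3-{[(4-methoxyphenyl)methoxy]methyl}-3-methyloxiran-2-yl]-3-methylpent-2-en-1-ol | OC/C=C(\C)CC[C@H]1O[C@]1(C)COCc1ccc(OC)cc1 | intermediate
10 | (2E)-5-[(2R,3R)-3-{[(4-methoxyphenyl)methoxy]methyl}-3-methyloxiran-2-yl]-3-methylpent-2-enal | O=C/C=C(\C)CC[C@H]1O[C@]1(C)COCc1ccc(OC)cc1 | intermediate
11 | (−)-α-pinene; (1S,5S)-2,6,6-trimethylbicyclo[3.1.1]hept-2-ene | CC1=CC[C@H]2C[C@@H]1C2(C)C | starting material
12 | borane–dimethyl sulfide | C[S+](C)[BH3-] | starting material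
13 | (+)-diisopinocampheylborane (from (−)-α-pinene; boron on C3 of each pinane, trans to the C2 methyl) | B([C@H]1C[C@H]2C[C@@H]([C@@H]1C)C2(C)C)[C@H]1C[C@H]2C[C@@H]([C@@H]1C)C2(C)C | intermediate
14 | 3-methylbuta-1,2-diene | CC(C)=C=C | starting material
15 | B-(3-methylbut-2-en-1-yl)diisopinocampheylborane (from 13) | CC(C)=CCB([C@H]1C[C@H]2C[C@@H]([C@@H]1C)C2(C)C)[C@H]1C[C@H]2C[C@@H]([C@@H]1C)C2(C)C | intermediate (not isolated)
16 | diisopinocampheylborinate ester of 17 (B–O bond at the C1 oxygen) | B([C@H]1C[C@H]2C[C@@H]([C@@H]1C)C2(C)C)([C@H]1C[C@H]2C[C@@H]([C@@H]1C)C2(C)C)O[C@H](C(C)(C)C=C)/C=C(\C)CC[C@H]1O[C@]1(C)COCc1ccc(OC)cc1 | intermediate (not isolated)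
17 | (4S,5E)-8-[(2R,3R)-3-{[(4-methoxyphenyl)methoxy]methyl}-3-methyloxiran-2-yl]-3,3,6-trimethylocta-1,5-dien-4-ol | O[C@H](C(C)(C)C=C)/C=C(\C)CC[C@H]1O[C@]1(C)COCc1ccc(OC)cc1 | intermediate
18 | chlorotriethylsilane | CC[Si](Cl)(CC)CC | starting material
19 | triethyl{[(4S,5E)-8-[(2R,3R)-3-{[(4-methoxyphenyl)methoxy]methyl}-3-methyloxiran-2-yl]-3,3,6-trimethylocta-1,5-dien-4-yl]oxy}silane | CC[Si](CC)(CC)O[C@H](C(C)(C)C=C)/C=C(\C)CC[C@H]1O[C@]1(C)COCc1ccc(OC)cc1 | intermediate
20 | 9-borabicyclo[3.3.1]nonane | B1C2CCCC1CCC2 | starting material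
21 | hydrogen peroxide | OO | starting material
22 | 9-alkyl-9-borabicyclo[3.3.1]nonane from 19 (boron on the terminal carbon C9) | CC[Si](CC)(CC)O[C@H](C(C)(C)CCB1C2CCCC1CCC2)/C=C(\C)CC[C@H]1O[C@]1(C)COCc1ccc(OC)cc1 | intermediate (not isolated)
23 | (4S,5E)-8-[(2R,3R)-3-{[(4-methoxyphenyl)methoxy]methyl}-3-methyloxiran-2-yl]-3,3,6-trimethyl-4-[(triethylsilyl)oxy]oct-5-en-1-ol | CC[Si](CC)(CC)O[C@H](C(C)(C)CCO)/C=C(\C)CC[C@H]1O[C@]1(C)COCc1ccc(OC)cc1 | intermediate
24 | 1-phenyl-1H-tetrazole-5-thiol | SC1=NN=NN1c1ccccc1 | starting material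
25 | tetrazolyl sulfide of 23 (C9–S) | CC[Si](CC)(CC)O[C@H](C(C)(C)CCSC1=NN=NN1c1ccccc1)/C=C(\C)CC[C@H]1O[C@]1(C)COCc1ccc(OC)cc1 | intermediate
26 | corresponding sulfoxide (configuration at sulfur undefined) | CC[Si](CC)(CC)O[C@H](C(C)(C)CCS(=O)C1=NN=NN1c1ccccc1)/C=C(\C)CC[C@H]1O[C@]1(C)COCc1ccc(OC)cc1 | intermediate (not isolated)
27 | corresponding sulfone | CC[Si](CC)(CC)O[C@H](C(C)(C)CCS(=O)(=O)C1=NN=NN1c1ccccc1)/C=C(\C)CC[C@H]1O[C@]1(C)COCc1ccc(OC)cc1 | intermediate
28 | {(2R,3R)-2-methyl-3-[(3E,5S)-3,6,6-trimethyl-8-[(1-phenyl-1H-tetrazol-5-yl)sulfonyl]-5-[(triethylsilyl)oxy]oct-3-en-1-yl]oxiran-2-yl}methanol | CC[Si](CC)(CC)O[C@H](C(C)(C)CCS(=O)(=O)C1=NN=NN1c1ccccc1)/C=C(\C)CC[C@H]1O[C@]1(C)CO | intermediate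
29 | (2S,3R)-2-methyl-3-[(3E,5S)-3,6,6-trimethyl-8-[(1-phenyl-1H-tetrazol-5-yl)sulfonyl]-5-[(triethylsilyl)oxy]oct-3-en-1-yl]oxirane-2-carbaldehyde | CC[Si](CC)(CC)O[C@H](C(C)(C)CCS(=O)(=O)C1=NN=NN1c1ccccc1)/C=C(\C)CC[C@H]1O[C@]1(C)C=O | intermediate
30 | potassium alkoxide of the macrocyclic β-hydroxy sulfone (ring as in 31 but C8 carries O−K+ and C9 the tetrazolylsulfonyl group; C8 and C9 configuration not controlled) | CC[Si](CC)(CC)O[C@H]1/C=C(\C)CC[C@H]2O[C@]2(C)C([O-])C(CC1(C)C)S(=O)(=O)C1=NN=NN1c1ccccc1.[K+] | intermediate (not isolated)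
31 | triethyl{[(1R,6S,7E,11R)-1,5,5,8-tetramethyl-12-oxabicyclo[9.1.0]dodeca-2,7-dien-6-yl]oxy}silane (C8=C9 alkene as an E/Z mixture) | CC[Si](CC)(CC)O[C@H]1/C=C(\C)CC[C@H]2O[C@]2(C)C=CCC1(C)C | intermediate
32 | triethyl{[(1R,4E,6S,11R)-4,7,7,11-tetramethyl-12-oxabicyclo[9.1.0]dodec-4-en-6-yl]oxy}silane | CC[Si](CC)(CC)O[C@H]1/C=C(\C)CC[C@H]2O[C@]2(C)CCCC1(C)C | intermediate
33 | (1R,4E,6S,11R)-4,7,7,11-tetramethyl-12-oxabicyclo[9.1.0]dodec-4-en-6-ol | O[C@H]1/C=C(\C)CC[C@H]2O[C@]2(C)CCCC1(C)C | intermediate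
34 | 4-methoxybenzoyl chloride | COc1ccc(C(Cl)=O)cc1 | starting material
35 | (1R,4E,6S,11R)-4,7,7,11-tetramethyl-12-oxabicyclo[9.1.0]dodec-4-en-6-yl 4-methoxybenzoate | COc1ccc(C(=O)O[C@H]2/C=C(\C)CC[C@H]3O[C@]3(C)CCCC2(C)C)cc1 | target

**Step count and risk**
Total step count: 18 (17 in the main line plus the one-step preparation of borane 13).
Longest linear sequence: 17 steps (geraniol 1 → 35 through steps 1–6 and 8–18).

The three steps most likely to fail:

Step 15 (closure of the 11-membered ring by olefination). The risk is oligomerisation and ring strain. Fallback, setting out from 23 and coming back at 32: close the same C8–C9 bond by sp3 alkylation instead of olefination. Treat 23 with PhSSPh and n-Bu3P to give the phenyl sulfide F1, oxidise it with (NH4)6Mo7O24·4H2O/H2O2 to the phenyl sulfone F2, and remove the benzyl-type ether with DDQ to give the epoxy alcohol F3. Convert F3 with Tf2O and 2,6-di-tert-butyl-4-methylpyridine at −78 °C into the epoxy triflate F4. Slow addition of KN(SiMe3)2 at high dilution (THF, −78 °C) alkylates the sulfonyl carbanion at the primary triflate carbon, which has no β-hydrogen and so cannot eliminate, to give the macrocyclic sulfone F5. Na(Hg)/Na2HPO4 in MeOH then removes the sulfonyl group to give 32, so 31 and the diimide step are bypassed.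

Step 8 (asymmetric reverse prenylation). The risk is an air-sensitive reagent and incomplete control at C1. Fallback, setting out from 10 and coming back at 17: make the same bond without reagent control and resolve. Barbier reaction of 10 with prenyl bromide and Zn in THF/aqueous NH4Cl (the allylzinc also reacts through its γ-carbon) gives the C1-epimeric alcohol mixture F6. Esterification with (S)-2-methoxy-2-phenylacetic acid (DCC, DMAP) gives the epimeric esters F7. Chromatography separates the 4S ester F8, assigned by the 1H NMR shift rule for O-methylmandelates, and LiOH in THF/MeOH/H2O returns 17.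

Step 2 (SeO2 allylic oxidation). The risk is modest yield and over-oxidation to the enal. Fallback, setting out from 3 and coming back at 5: build the C8 alcohol by cleavage and olefination. mCPBA (1 equiv, CH2Cl2, −20 °C) epoxidises the more electron-rich distal alkene to the racemic epoxide F9. H5IO6 in THF/H2O cleaves it to the aldehyde F10. Wittig reaction with Ph3P=C(CH3)CO2Et gives the E-enoate F11, and i-Bu2AlH (CH2Cl2, −78 °C) reduces it to 5.

**Further compounds**
F1 | step 15 | triethyl{[(4S,5E)-8-[(2R,3R)-3-{[(4-methoxyphenyl)methoxy]methyl}-3-methyloxiran-2-yl]-3,3,6-trimethyl-1-(phenylsulfanyl)oct-5-en-4-yl]oxy}silane | CC[Si](CC)(CC)O[C@H](C(C)(C)CCSc1ccccc1)/C=C(\C)CC[C@H]1O[C@]1(C)COCc1ccc(OC)cc1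
F2 | step 15 | triethyl{[(4S,5E)-8-[(2R,3R)-3-{[(4-methoxyphenyl)methoxy]methyl}-3-methyloxiran-2-yl]-3,3,6-trimethyl-1-(phenylsulfonyl)oct-5-en-4-yl]oxy}silane | CC[Si](CC)(CC)O[C@H](C(C)(C)CCS(=O)(=O)c1ccccc1)/C=C(\C)CC[C@H]1O[C@]1(C)COCc1ccc(OC)cc1
F3 | step 15 | {(2R,3R)-2-methyl-3-[(3E,5S)-3,6,6-trimethyl-8-(phenylsulfonyl)-5-[(triethylsilyl)oxy]oct-3-en-1-yl]oxiran-2-yl}methanol | CC[Si](CC)(CC)O[C@H](C(C)(C)CCS(=O)(=O)c1ccccc1)/C=C(\C)CC[C@H]1O[C@]1(C)CO
F4 | step 15 | {(2R,3R)-2-methyl-3-[(3E,5S)-3,6,6-trimethyl-8-(phenylsulfonyl)-5-[(triethylsilyl)oxy]oct-3-en-1-yl]oxiran-2-yl}methyl trifluoromethanesulfonate | CC[Si](CC)(CC)O[C@H](C(C)(C)CCS(=O)(=O)c1ccccc1)/C=C(\C)CC[C@H]1O[C@]1(C)COS(=O)(=O)C(F)(F)F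
F5 | step 15 | triethyl{[(1R,4E,6S,11R)-4,7,7,11-tetramethyl-9-(phenylsulfonyl)-12-oxabicyclo[9.1.0]dodec-4-en-6-yl]oxy}silane (configuration at the sulfonyl carbon not controlled) | CC[Si](CC)(CC)O[C@H]1/C=C(\C)CC[C@H]2O[C@]2(C)CC(CC1(C)C)S(=O)(=O)c1ccccc1
F6 | step 8 | (5E)-8-[(2R,3R)-3-{[(4-methoxyphenyl)methoxy]methyl}-3-methyloxiran-2-yl]-3,3,6-trimethylocta-1,5-dien-4-ol as the 4R/4S mixture | OC(C(C)(C)C=C)/C=C(\C)CC[C@H]1O[C@]1(C)COCc1ccc(OC)cc1
F7 | step 8 | (2S)-2-methoxy-2-phenylacetates of F6 as the 4R/4S mixture | CO[C@H](C(=O)OC(C(C)(C)C=C)/C=C(\C)CC[C@H]1O[C@]1(C)COCc1ccc(OC)cc1)c1ccccc1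
F8 | step 8 | (4S,5E)-8-[(2R,3R)-3-{[(4-methoxyphenyl)methoxy]methyl}-3-methyloxiran-2-yl]-3,3,6-trimethylocta-1,5-dien-4-yl (2S)-2-methoxy-2-phenylacetate | CO[C@H](C(=O)O[C@H](C(C)(C)C=C)/C=C(\C)CC[C@H]1O[C@]1(C)COCc1ccc(OC)cc1)c1ccccc1
F9 | step 2 | tert-butyl{[(2E)-5-(3,3-dimethyloxiran-2-yl)-3-methylpent-2-en-1-yl]oxy}diphenylsilane (racemic) | CC(C)(C)[Si](c1ccccc1)(c1ccccc1)OC/C=C(\C)CCC1OC1(C)C
F10 | step 2 | (4E)-6-{[tert-butyl(diphenyl)silyl]oxy}-4-methylhex-4-enal | CC(C)(C)[Si](c1ccccc1)(c1ccccc1)OC/C=C(\C)CCC=O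
F11 | step 2 | ethyl (2E,6E)-8-{[tert-butyl(diphenyl)silyl]oxy}-2,6-dimethylocta-2,6-dienoate | CC(C)(C)[Si](c1ccccc1)(c1ccccc1)OC/C=C(\C)CC/C=C(\C)C(=O)OCC
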